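## Analysis of the target

The target 21 is an open-chain tridecane whose only ring is the arene: C1 is a benzylic methylene carrying a 3-hydroxy-5-methoxyphenyl group, C2 bears the acetoxy group, C3–C7 are five methylenes, C8 bears a free hydroxyl, and C9–C13 form an n-pentyl tail. The two stereocentres, C2 (R) and C8 (S), are five methylenes apart, so neither can direct the other and each needs an external source of asymmetry. C8 is the hard one, because its two carbon substituents, pentyl and the pentamethylene tether, are identical for five atoms and offer a reagent nothing to grip. The sensitive groups are the secondary acetate (lost to base, hydride and organometallics, so it must come late), the free phenol (acidic, to be masked during Grignard chemistry) and the aryl methyl ether (which rules out hard Lewis-acid deprotections); in addition, the two secondary hydroxyls must be told apart so that only O2 is acetylated. The strategy rests on a hidden symmetry: if the arylmethyl group at C2 and the pentyl group at C8 are both read simply as outer substituents, the oxygens at C2 and C8 point the same way in space, and the opposite descriptors arise only because CH2Ar outranks the tether at C2 while the tether outranks pentyl at C8. The C1–C9 segment with oxygen at C2 and C8 is therefore twofold-symmetric and maps onto (2R,8R)-1,9-dichlorononane-2,8-diol 9. In 9 each carbinol is flanked by a chloromethyl group and the tether, a pair that is easy to distinguish, and C1 and C9 are latent electrophiles for attaching the aryl and butyl groups.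

## Retrosynthetic reasoning

**O–benzyl bonds (21 from 19).** The last disconnection removes two benzyl ethers, one on the phenol and one on O8, from the fully assembled acetate 19. Benzyl is preferred to silyl on both oxygens because one neutral hydrogenolysis frees both without exposing the C2 acetate to fluoride or base in the presence of a phenoxide. The half-deprotected phenol 20 is passed through on the way.

**O2–acyl bond (19 from 18).** The acetate is cut back to the alcohol 18. At that stage O2 is the only free hydroxyl, so acetylation needs no selectivity, and it follows the last organometallic step.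

**C1–aryl bond (18 from 14 and 16).** Cutting the benzylic bond turns C1–C2 into the terminal epoxide of 14 and the arene into the Grignard reagent 17, made from bromide 16, the benzyl ether of commercial phenol 15. This cut is preferred because the nucleophile attacks C1, not the stereocentre, so C2 keeps its configuration and no asymmetric step is needed there.

**C9–C10 bond (14 from 13, and 13 from 11 and 12).** The benzyl ether 14 comes from the epoxy alcohol 13, which is the product of opening one epoxide of the twofold-symmetric bis-epoxide 11 with butylmagnesium chloride 12. Since the two epoxides of 11 are equivalent, either may react; the opening itself distinguishes C8 (hydroxyl, protected next) from C2 (still an epoxide). Butyl goes in first because the hydroxyl released first must be the one that is masked and ends up unacetylated.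

**Epoxide C–O bonds (11 from 9).** Both epoxides are traced to the chlorohydrin units of diol 9. Ring closure involves only the primary C–Cl carbons, so the configuration is carried over unchanged.

**C2–H and C8–H bonds (9 from 7).** Both stereocentres are traced to the carbonyl groups of the symmetric diketone 7, through the hydroxy ketone 8. The forward reaction must deliver hydride to the same face of two equivalent chloromethyl ketones. This is the step that replaces the intractable pentyl-versus-tether discrimination by a chloromethyl-versus-tether discrimination, and it is done enzymatically.

**C1–C2 and C8–C9 bonds (7 from 3 and 4, and 3 from 1).** The two chloromethyl carbons, each with its chlorine, come from two molecules of chloroiodomethane 4 through chloromethyllithium 5, one adding to each terminus of the bis-Weinreb amide 3. The adduct 6 holds the ketone oxidation level until work-up. Amide 3 is made in one step from pimeloyl chloride 1 by way of the half-amide 2.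

## Alternatives that were turned down

Alternative 1: The benzene ring itself is disconnected. The bond from the phenol carbon to its neighbouring CH and the bond from the methoxy-bearing carbon to the CH next to the chain-bearing carbon are cut. This leads to the 3-substituted cyclobutenone A2, which carries the complete C1–C13 chain, and methoxyacetylene A3. In the forward sense A2 is heated with A3 (Danheiser benzannulation): four-electron ring opening of A2, regioselective [2+2] addition of A3 to the ketene so formed, a second four-electron opening, six-electron closure and tautomerisation should give phenol A1, the C8 silyl ether of 21, and desilylation would finish. In its favour, the 1,3,5-pattern of OH, OCH3 and alkyl is formed regiospecifically and the phenol appears free, so it never needs a protecting group. On that point it is stronger than the chosen route, which has to mask and unmask the phenol of 15. Against it: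
- The ring it builds can be bought with the correct substitution (15).
- Both stereocentres, including the difficult C8, must already be present in A2 and get no help from the key step.
- A2 has an acetoxy group on the carbon next to the acidified γ-methylene of the enone, so vinylogous β-elimination of the acetoxy group threatens at benzannulation temperatures.
- A3 is volatile, unstable and has to be prepared.
- The product phenol can be acylated by the ketene intermediate.

The chosen strategy spends its key step on the real problem, the two remote carbinols, and reaches the arylated chain in fewer operations.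

Alternative 2: The C7–C8 bond is cut. C8 with its pentyl group comes from hexyl N,N-diisopropylcarbamate A5, and C1–C7 from the primary pinacol boronic ester A6, which already carries C2 as a silyl ether and the benzyl-protected arene. In the forward sense A5 is deprotonated enantioselectively by a sec-alkyllithium and a chiral diamine, the lithiated carbamate is captured by A6, and 1,2-migration of C7 from boron to carbon should give the secondary boronic ester A4. Oxidation of the C–B bond with retention then reveals the C8 hydroxyl. In its favour, C8 is set by which enantiotopic hydrogen is removed, so the pentyl/tether similarity is irrelevant. The outcome is predictable without a screen, and either C8 epimer is available by switching the diamine antipode. On C8 it is as strong as the chosen route, and stronger in predictability and stereodivergence. Against it: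
- It needs a stoichiometric chiral base at −78 °C.
- It does nothing for C2, which requires a second asymmetric operation on the way to A6.
- A6 is itself a multistep compound.
- After oxidation the free hydroxyl sits at C8 and the protected one at C2, the reverse of what 21 needs, so a protecting-group exchange of several steps must precede acetylation.

The chosen strategy offers one catalytic operation for both stereocentres, a separable diastereomer as the main stereochemical error, and a shorter sequence.

Alternative 3: The C2–C3 bond is cut. The electrophile is the racemic 1-bromoalkyl acetate A8, made from the arylacetaldehyde A10 and acetyl bromide A11; the nucleophile is the alkylzinc reagent A9, which contains C3–C13 with C8 as a silyl ether. In the forward sense a chiral nickel catalyst should convert both enantiomers of A8, through a common C2 radical, into one enantiomer of the bis-silyl ether A7 by coupling with A9, and desilylation would give 21. In its favour, C2 arrives already acetylated, so no late acetylation and no ordering of events are needed to tell the two hydroxyls apart, and the assembly is convergent. On endgame economy it is stronger than the chosen route. Against it: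
- A10 is an enolisable arylacetaldehyde prone to self-condensation.
- A8 is a labile α-bromoalkyl ester with benzylic β-hydrogens that can lose HBr to a conjugated enol acetate.
- The C2 organonickel intermediate has the same benzylic β-hydrogens available for β-hydride elimination.
- The catalyst has to distinguish a flexible benzyl arm from an alkyl arm at a centre carrying only a small acetoxy group.
- C8 must still be set separately inside A9, where the pentyl/tether problem returns.

The chosen strategy pays with a protect, acetylate, deprotect endgame, but it sets both centres together and uses robust intermediates.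

Key step: step 3

Remark: a ketoreductase of Prelog-type selectivity that accepts 1-chloroalkan-2-ones and isopropanol as co-substrate is assumed to be available from a standard screening panel; the enzyme is specified by cofactor and stereochemical sense only.
Remark: butylmagnesium chloride 12 is taken as the commercial THF solution.

## Route

Step 1
Reactants: 1 heptanedioyl dichloride (pimeloyl chloride)
Product: 3 N1,N7-dimethoxy-N1,N7-dimethylheptanediamide, via half-amide acid chloride 2 (not isolated)
Conditions: MeNHOMe·HCl (2.2 equiv), K2CO3, H2O/EtOAc, 0 °C → rt
Reagents that add atoms: N,O-dimethylhydroxylamine hydrochloride, CNOC.Cl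
Why: Schotten–Baumann acylation; at 0 °C the acid chloride termini acylate the liberated hydroxylamine faster than they hydrolyse, and the Weinreb amide is stable to aqueous carbonate.

Step 2
Reactants: 3 N1,N7-dimethoxy-N1,N7-dimethylheptanediamide; 4 chloroiodomethane (two equivalents are consumed)
Product: 7 1,9-dichlorononane-2,8-dione, via chloromethyllithium 5 (not isolated), via dilithium bis-hemiaminal adduct 6 (not isolated)
Conditions: 4 (3.0 equiv), MeLi·LiBr (2.8 equiv) added dropwise to 3 + 4, THF/Et2O, −78 °C; then 1 M HCl, −78 → 0 °C
Reagents that add atoms: chloroiodomethane (second equivalent of 4), ClCI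
Why: Iodine–lithium exchange between MeLi and 4 gives carbenoid 5 in the presence of the amide (Barbier mode), so it is trapped before it can α-eliminate; one ClCH2 unit is delivered to each of the two amide termini, which is why 4 is used in twofold amount plus a small excess. Nucleophilic acyl substitution on each Weinreb amide stops at the chelated tetrahedral adduct 6, which releases the chloromethyl ketone only on acidic quench, so no second addition occurs at either carbonyl.

Step 3
Reactants: 7 1,9-dichlorononane-2,8-dione
Product: 9 (2R,8R)-1,9-dichlorononane-2,8-diol, via (8R)-1,9-dichloro-8-hydroxynonan-2-one 8 (not isolated)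
Conditions: Prelog-type NADPH-dependent ketoreductase, NADP+ (cat.), i-PrOH (15% v/v), KH2PO4/K2HPO4 buffer (0.1 M, pH 7.0), 30 °C
Reagents that add atoms: none
Why: In the active site the carbonyl oxygen is held by the catalytic acid of the enzyme and hydride passes from C4 of bound NADPH to the carbonyl carbon while the oxygen is protonated; the oxidised cofactor is reduced again by the same enzyme at the cost of isopropanol, and the electron-poor α-chloro ketone lies far on the alcohol side of that equilibrium. The closest known reaction type is the ketoreductase (alcohol dehydrogenase) reduction of chloromethyl ketones to chlorohydrins, together with the twofold enzymatic reduction of symmetric diketones; here the two are combined on one substrate. No ring is closed and no skeletal bond is made: two C–H bonds form, at C2 and C8, one after the other by way of hydroxy ketone 8. Each new stereocentre is controlled by the enzyme alone: the chloromethyl group sits in the small pocket and the methylene tether in the large one, so hydride reaches the si face of each carbonyl (the Prelog face here, since the small group has the higher CIP rank) and both carbinols come out R. The step needs enantiofacial selectivity at two equivalent sites, complete reduction of the second carbonyl and no attack on the C–Cl bonds. The substrate secures this through the large difference in size and polarity between ClCH2 and the tether, through the five-methylene spacer that lets each terminus behave as an isolated 1-chloroalkan-2-one, and through the neutral pH at which neither chlorohydrin closes or hydrolyses. Because the two ends are reduced independently, a wrong-face event leads mostly to the meso diol, a diastereomer removable by chromatography or crystallisation, so the R,R diol should be enriched beyond the single-site selectivity (Horeau-type amplification).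

Step 4
Reactants: 9 (2R,8R)-1,9-dichlorononane-2,8-diol
Product: 11 (2R,2'R)-2,2'-(pentane-1,5-diyl)bis(oxirane), via (2R)-1-chloro-7-[(2R)-oxiran-2-yl]heptan-2-ol 10 (not isolated)
Conditions: NaOH (2 M aq), THF, 0 °C → rt
Reagents that add atoms: none
Why: Twofold intramolecular Williamson etherification (3-exo-tet); each alkoxide displaces the neighbouring primary chloride, the C–O bonds at the stereocentres are untouched, and both centres stay R.

Step 5
Reactants: 11 (2R,2'R)-2,2'-(pentane-1,5-diyl)bis(oxirane) (in excess, unreacted part recovered); 12 butylmagnesium chloride
Product: 13 (6S)-11-[(2R)-oxiran-2-yl]undecan-6-ol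
Conditions: CuI (10 mol%), THF, −40 → −20 °C, slow addition of 12; then aq NH4Cl
Reagents that add atoms: none
Why: Copper-catalysed Grignard opening of a terminal epoxide; the butylcuprate attacks the unsubstituted carbon C9 in SN2 fashion, so the C8–O bond keeps its configuration (the descriptor becomes S only because the tether now outranks pentyl). The two epoxides of 11 are homotopic, so whichever reacts gives the same product, and excess 11 with slow addition of 12 should hold double addition down.

Step 6
Reactants: 13 (6S)-11-[(2R)-oxiran-2-yl]undecan-6-ol
Product: 14 (2R)-2-[(6S)-6-(benzyloxy)undecyl]oxirane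
Conditions: NaH, BnBr, THF/DMF, 0 °C → rt
Reagents that add atoms: benzyl bromide, BrCc1ccccc1
Why: Williamson etherification of the sodium alkoxide; the remote epoxide is spared because intramolecular attack would need an eight- or nine-membered ring and intermolecular opening by a hindered secondary alkoxide is slow at this temperature.

Step 7
Reactants: 15 3-bromo-5-methoxyphenol
Product: 16 1-(benzyloxy)-3-bromo-5-methoxybenzene
Conditions: BnBr, K2CO3, DMF, rt
Reagents that add atoms: benzyl bromide, BrCc1ccccc1
Why: Phenoxide O-alkylation (Williamson); the benzyl ether removes the acidic proton before Grignard formation and is later cleaved together with the C8 benzyl ether.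

Step 8
Reactants: 14 (2R)-2-[(6S)-6-(benzyloxy)undecyl]oxirane; 16 1-(benzyloxy)-3-bromo-5-methoxybenzene
Product: 18 (2R,8S)-8-(benzyloxy)-1-[3-(benzyloxy)-5-methoxyphenyl]tridecan-2-ol, via [3-(benzyloxy)-5-methoxyphenyl]magnesium bromide 17 (not isolated)
Conditions: 16, Mg, THF, 45 °C; then CuI (10 mol%), 14, THF, −30 → 0 °C; aq NH4Cl
Reagents that add atoms: none
Why: Magnesium insertion gives aryl Grignard 17, and copper-catalysed opening of the terminal epoxide takes place at the CH2 carbon C1 in SN2 fashion, so the C2–O bond and its R configuration are retained. CuI suppresses halohydrin formation and Lewis-acid rearrangement of the epoxide, and both benzyl ethers are inert to the organometallic.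

Step 9
Reactants: 18 (2R,8S)-8-(benzyloxy)-1-[3-(benzyloxy)-5-methoxyphenyl]tridecan-2-ol
Product: 19 (2R,8S)-8-(benzyloxy)-1-[3-(benzyloxy)-5-methoxyphenyl]tridecan-2-yl acetate
Conditions: Ac2O, pyridine, DMAP (cat.), CH2Cl2, rt
Reagents that add atoms: acetic anhydride, CC(=O)OC(C)=O
Why: DMAP-catalysed acylation of the only free hydroxyl; O8 and the phenol are benzylated, so the acetate can go only to O2, and the C2–O bond is not broken.

Step 10
Reactants: 19 (2R,8S)-8-(benzyloxy)-1-[3-(benzyloxy)-5-methoxyphenyl]tridecan-2-yl acetate
Product: 21 (2R,8S)-8-hydroxy-1-(3-hydroxy-5-methoxyphenyl)tridecan-2-yl acetate, via (2R,8S)-8-(benzyloxy)-1-(3-hydroxy-5-methoxyphenyl)tridecan-2-yl acetate 20 (not isolated)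
Conditions: H2 (1 atm), Pd/C (10%), EtOAc/EtOH, rt
Reagents that add atoms: none
Why: Heterogeneous hydrogenolysis of benzyl ethers; the aryl benzyl ether should cleave first (20) and the secondary alkyl benzyl ether follows. The acetate, the aryl methyl ether and the homobenzylic C2–O bond are not hydrogenolysed under these conditions, and no stereocentre is touched.

## Compound list

1 | heptanedioyl dichloride (pimeloyl chloride) | O=C(Cl)CCCCCC(Cl)=O | starting material
2 | 7-[methoxy(methyl)amino]-7-oxoheptanoyl chloride | CON(C)C(=O)CCCCCC(Cl)=O | intermediate
3 | N1,N7-dimethoxy-N1,N7-dimethylheptanediamide | CON(C)C(=O)CCCCCC(=O)N(C)OC | intermediate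
4 | chloroiodomethane | ClCI | starting material
5 | chloromethyllithium | [Li]CCl | intermediate
6 | dilithium 1,9-dichloro-2,8-bis[methoxy(methyl)amino]nonane-2,8-bis(olate) (configuration at the two transient centres undefined) | ClCC(O[Li])(CCCCCC(O[Li])(CCl)N(C)OC)N(C)OC | intermediate
7 | 1,9-dichlorononane-2,8-dione | ClCC(=O)CCCCCC(=O)CCl | intermediate
8 | (8R)-1,9-dichloro-8-hydroxynonan-2-one | ClCC(=O)CCCCC[C@H](CCl)O | intermediate
9 | (2R,8R)-1,9-dichlorononane-2,8-diol | ClC[C@H](O)CCCCC[C@H](CCl)O | intermediate
10 | (2R)-1-chloro-7-[(2R)-oxiran-2-yl]heptan-2-ol | ClC[C@H](O)CCCCC[C@@H]1CO1 | intermediate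
11 | (2R,2'R)-2,2'-(pentane-1,5-diyl)bis(oxirane) | C1O[C@@H]1CCCCC[C@@H]1CO1 | intermediate
12 | butylmagnesium chloride | CCCC[Mg]Cl | starting material
13 | (6S)-11-[(2R)-oxiran-2-yl]undecan-6-ol | CCCCC[C@H](O)CCCCC[C@@H]1CO1 | intermediate
14 | (2R)-2-[(6S)-6-(benzyloxy)undecyl]oxirane | CCCCC[C@H](OCc1ccccc1)CCCCC[C@@H]1CO1 | intermediate
15 | 3-bromo-5-methoxyphenol | COc1cc(O)cc(Br)c1 | starting material
16 | 1-(benzyloxy)-3-bromo-5-methoxybenzene | COc1cc(OCc2ccccc2)cc(Br)c1 | intermediate
17 | [3-(benzyloxy)-5-methoxyphenyl]magnesium bromide | COc1cc(OCc2ccccc2)cc([Mg]Br)c1 | intermediate
18 | (2R,8S)-8-(benzyloxy)-1-[3-(benzyloxy)-5-methoxyphenyl]tridecan-2-ol | CCCCC[C@H](OCc1ccccc1)CCCCC[C@H](Cc1cc(OCc2ccccc2)cc(OC)c1)O | intermediate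
19 | (2R,8S)-8-(benzyloxy)-1-[3-(benzyloxy)-5-methoxyphenyl]tridecan-2-yl acetate | CCCCC[C@H](OCc1ccccc1)CCCCC[C@H](Cc1cc(OCc2ccccc2)cc(OC)c1)OC(C)=O | intermediate
20 | (2R,8S)-8-(benzyloxy)-1-(3-hydroxy-5-methoxyphenyl)tridecan-2-yl acetate | CCCCC[C@H](OCc1ccccc1)CCCCC[C@H](Cc1cc(O)cc(OC)c1)OC(C)=O | intermediate
21 | (2R,8S)-8-hydroxy-1-(3-hydroxy-5-methoxyphenyl)tridecan-2-yl acetate | CCCCC[C@H](O)CCCCC[C@H](Cc1cc(O)cc(OC)c1)OC(C)=O | target

## Step count and weak points

Total: 10 steps. Longest linear sequence: 9 steps (steps 1–6 and 8–10, from pimeloyl chloride 1); step 7 is a one-step side branch.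

**Step 3 (key step).** The most likely failure is incomplete facial discrimination at one or both carbonyls. Other risks are stalling after the first reduction, because diketone 7 is poorly soluble or the products inhibit the enzyme, and slow inactivation of the enzyme through alkylation by the chloromethyl ketone. Fallback, setting out from 7 and returning at 11: 7 is reduced without stereocontrol (NaBH4, MeOH, 0 °C) to the stereoisomer mixture of 1,9-dichlorononane-2,8-diol F1. Aqueous NaOH closes this to the stereoisomer mixture of 2,2'-(pentane-1,5-diyl)bis(oxirane) F2. F2 is then subjected to hydrolytic kinetic resolution with about one equivalent of water and the enantiomer of (salen)Co(OAc) that hydrates S-configured epoxide termini; this is a trivalent-cobalt complex of N,N'-bis(3,5-di-tert-butylsalicylidene)cyclohexane-1,2-diamine. Every molecule with an S terminus is converted into a polar diol or tetraol, and only the R,R bis-epoxide 11 should survive. At most a quarter of the material can be retained, but the double selection again favours high enantiomeric purity.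

**Step 5.** The likely problem is over-reaction at the second epoxide, which consumes material irreversibly, together with competing opening of an epoxide by chloride from the magnesium salt. Because the two epoxides react independently, throughput also depends on clean recovery of unreacted 11. Fallback, setting out from 9 and returning at 13: the desymmetrisation is moved to a protecting-group step, where nothing is lost. Diol 9 is mono-silylated (TBSCl, imidazole, DMF) to (2R,8R)-8-[(tert-butyldimethylsilyl)oxy]-1,9-dichlorononan-2-ol F3; unreacted 9 and the bis-silyl ether are easily separated and recycled. Aqueous NaOH closes the free chlorohydrin to tert-butyl{[(2R)-1-chloro-7-[(2R)-oxiran-2-yl]heptan-2-yl]oxy}dimethylsilane F4, which has only one epoxide. Compound 12 with CuI opens it to (6S,12R)-12-[(tert-butyldimethylsilyl)oxy]-13-chlorotridecan-6-ol F5. TBAF in THF removes the silyl group, and the alkoxide of (2R,8S)-1-chlorotridecane-2,8-diol F6 formed in the flask displaces chloride and gives 13.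

**Step 2.** The carbenoid 5 may decompose by α-elimination before it is trapped, the twofold substitution may stop at the half-reacted amide ketone, or 6 may collapse early and take up a further equivalent of 5. Fallback, setting out from 1 and returning at 7 (Nierenstein-type sequence): 1 is treated with excess diazomethane in Et2O at 0 °C to give 1,9-bis(diazo)nonane-2,8-dione F7. Anhydrous HCl in Et2O then converts both diazoketone groups into chloromethyl ketones with loss of nitrogen. This route needs no organolithium but requires the precautions for diazomethane.

**Step 8.** Magnesium insertion into the electron-rich bromide 16 may be sluggish and accompanied by biaryl coupling. If copper turnover is poor, magnesium halide may open the epoxide to a halohydrin or rearrange it. Fallback, setting out from 14 and 16 and returning at 18: a nickel-catalysed reductive cross-electrophile coupling that needs no preformed organometallic (NiCl2·glyme, 2,2'-bipyridine, NaI as co-catalyst, Et3N·HCl, Zn, DMPU, rt). Iodide opens the epoxide at C1 to (2R,8S)-8-(benzyloxy)-1-iodotridecan-2-ol F8 in the flask, and the primary alkyl iodide is coupled with the aryl bromide at nickel. The C2–O bond is never broken, so the configuration is kept.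

## Further compounds

F1 | step 3 | 1,9-dichlorononane-2,8-diol (mixture of R,R, S,S and meso isomers) | ClCC(O)CCCCCC(O)CCl
F2 | step 3 | 2,2'-(pentane-1,5-diyl)bis(oxirane) (mixture of R,R, S,S and meso isomers) | C1OC1CCCCCC1CO1
F3 | step 5 | (2R,8R)-8-[(tert-butyldimethylsilyl)oxy]-1,9-dichlorononan-2-ol | ClC[C@H](O)CCCCC[C@H](CCl)O[Si](C)(C)C(C)(C)C
F4 | step 5 | tert-butyl{[(2R)-1-chloro-7-[(2R)-oxiran-2-yl]heptan-2-yl]oxy}dimethylsilane | C1O[C@@H]1CCCCC[C@H](CCl)O[Si](C)(C)C(C)(C)C
F5 | step 5 | (6S,12R)-12-[(tert-butyldimethylsilyl)oxy]-13-chlorotridecan-6-ol | CCCCC[C@H](O)CCCCC[C@H](CCl)O[Si](C)(C)C(C)(C)C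
F6 | step 5 | (2R,8S)-1-chlorotridecane-2,8-diol | CCCCC[C@H](O)CCCCC[C@H](CCl)O
F7 | step 2 | 1,9-bis(diazo)nonane-2,8-dione | [N-]=[N+]=CC(=O)CCCCCC(=O)C=[N+]=[N-]
F8 | step 8 | (2R,8S)-8-(benzyloxy)-1-iodotridecan-2-ol | CCCCC[C@H](OCc1ccccc1)CCCCC[C@H](CI)O
A1 | alternative 1 | (2R,8S)-8-[(tert-butyldimethylsilyl)oxy]-1-(3-hydroxy-5-methoxyphenyl)tridecan-2-yl acetate | CCCCC[C@H](O[Si](C)(C)C(C)(C)C)CCCCC[C@H](Cc1cc(O)cc(OC)c1)OC(C)=O
A2 | alternative 1 | (2R,8S)-8-[(tert-butyldimethylsilyl)oxy]-1-(3-oxocyclobut-1-en-1-yl)tridecan-2-yl acetate | CCCCC[C@H](O[Si](C)(C)C(C)(C)C)CCCCC[C@H](CC1=CC(=O)C1)OC(C)=O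
A3 | alternative 1 | methoxyacetylene (methoxyethyne) | COC#C
A4 | alternative 2 | 2-[(6S,12R)-13-(3-benzyloxy-5-methoxyphenyl)-12-(tert-butyldimethylsilyloxy)tridecan-6-yl]-4,4,5,5-tetramethyl-1,3,2-dioxaborolane | CCCCC[C@H](B1OC(C)(C)C(C)(C)O1)CCCCC[C@H](Cc1cc(OCc2ccccc2)cc(OC)c1)O[Si](C)(C)C(C)(C)C
A5 | alternative 2 | hexyl N,N-diisopropylcarbamate | CCCCCCOC(=O)N(C(C)C)C(C)C
A6 | alternative 2 | tert-butyl{[(2R)-1-(3-benzyloxy-5-methoxyphenyl)-7-(4,4,5,5-tetramethyl-1,3,2-dioxaborolan-2-yl)heptan-2-yl]oxy}dimethylsilane | CC1(C)OB(CCCCC[C@H](Cc2cc(OCc3ccccc3)cc(OC)c2)O[Si](C)(C)C(C)(C)C)OC1(C)C
A7 | alternative 3 | (2R,8S)-8-[(tert-butyldimethylsilyl)oxy]-1-{3-[(tert-butyldimethylsilyl)oxy]-5-methoxyphenyl}tridecan-2-yl acetate | CCCCC[C@H](O[Si](C)(C)C(C)(C)C)CCCCC[C@H](Cc1cc(O[Si](C)(C)C(C)(C)C)cc(OC)c1)OC(C)=O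
A8 | alternative 3 | rac-1-bromo-2-{3-[(tert-butyldimethylsilyl)oxy]-5-methoxyphenyl}ethyl acetate | CC(=O)OC(Br)Cc1cc(O[Si](C)(C)C(C)(C)C)cc(OC)c1
A9 | alternative 3 | [(6S)-6-[(tert-butyldimethylsilyl)oxy]undecyl]zinc iodide | CCCCC[C@H](O[Si](C)(C)C(C)(C)C)CCCCC[Zn]I
A10 | alternative 3 | 2-{3-[(tert-butyldimethylsilyl)oxy]-5-methoxyphenyl}acetaldehyde | O=CCc1cc(O[Si](C)(C)C(C)(C)C)cc(OC)c1
A11 | alternative 3 | acetyl bromide | CC(=O)Br
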